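## Retrosynthetic overview

1. The target comes from the cis-fused 3α,4α-diol 22 by esterifying O3 with epoxy acid 26 (from angelic acid by Sharpless epoxidation) and acetylating O4. Diol 22 comes from the 3-ene 18 by a Woodward cis-hydroxylation on the concave α face.
2. Alkene 18 comes from the cis-fused 3,8-dione 14 by C3-selective hydride reduction and syn-dehydration. The two epimerisable α-keto centres of 14 (C4, C7) are first converged through its C3 dioxolane 15.
3. The strategy rests on ring B (C5–C6–C7–C8–C9–C10). Its C5–C6 bond joins the β-carbon of the ring A enone (C3=O, C4=C5) to the β-carbon of an exocyclic enone (C8=O, C7=C6H2, isopropyl on C7). Hence 14 comes from bis-enone 13 by cathodic β,β-hydrocoupling.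
4. Bis-enone 13 comes from aldehyde 9 and vinyl triflate 11 (Nozaki–Hiyama–Kishi coupling, oxidation). Aldehyde 9 comes from (R)-4-allyl-2,4-dimethylcyclohexenone 8, made from 2-methylcyclohexane-1,3-dione by Pd-catalysed decarboxylative allylation of enol carbonate 5 and Stork–Danheiser transposition.
5. Ring order: ring A is present from the start, ring B closes in the key step, and the oxirane of the acyl group is made separately.

Key step: step 10

## Remarks on the chemistry

- Eudesmane numbering is used for the bicycle. β is the face of the C10 methyl group, α the opposite face; 5β-H with 10β-methyl is the cis ring fusion. "Steroid-like conformer" means the chair–chair form with C9 axial on ring A and the C10 methyl axial on ring B.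
- Assumption: the PHOX ligand transmits the same facial sense as with allyl 2-methylcyclohexenyl carbonate, where the (S)-ligand gives the (S)-ketone; the (R)-ligand is therefore specified in step 4.
- The cathodic step fixes C5 only. The 4β,7β and 4α,7α epimers of dione 14 are each all-equatorial in one of the two cis-decalin conformers and should be close in energy. The route therefore converges them through ketal 15 and does not expose free 14 or alkene 18 to base.

## Route

Step 1
Reactants: 1 2-methylcyclohexane-1,3-dione
Product: 2 3-isobutoxy-2-methylcyclohex-2-en-1-one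
Conditions: i-BuOH, TsOH·H2O (cat.), PhH, reflux, Dean–Stark
Reagents that add atoms: 2-methylpropan-1-ol CC(C)CO
Why: Acid-catalysed enol etherification of the cyclic 1,3-dione with removal of water gives the vinylogous ester; no stereocentre is formed.

Step 2
Reactants: 2 3-isobutoxy-2-methylcyclohex-2-en-1-one
Product: 3 (±)-3-isobutoxy-2,6-dimethylcyclohex-2-en-1-one
Conditions: LDA (LiN(iPr)2), THF, −78 °C; MeI, −78 → 0 °C
Reagents that add atoms: iodomethane CI
Why: Kinetic deprotonation of a vinylogous ester occurs at the α' carbon and the cross-conjugated enolate is C-methylated (Stork–Danheiser alkylation); the new centre is racemic and is erased in step 3.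

Step 3
Reactants: 3 (±)-3-isobutoxy-2,6-dimethylcyclohex-2-en-1-one; 4 allyl chloroformate
Product: 5 allyl (5-isobutoxy-2,6-dimethylcyclohexa-1,5-dien-1-yl) carbonate
Conditions: LDA, TMEDA, THF, −78 °C; then 4, −78 °C
Reagents that add atoms: none
Why: LDA again removes the α' proton and the hindered tetrasubstituted enolate is acylated on oxygen by the chloroformate in the presence of TMEDA (enolate O-acylation), any C-acylated β-keto ester being funnelled through the same palladium enolate in step 4.

Step 4
Reactants: 5 allyl (5-isobutoxy-2,6-dimethylcyclohexa-1,5-dien-1-yl) carbonate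
Product: 6 (R)-6-allyl-3-isobutoxy-2,6-dimethylcyclohex-2-en-1-one
Conditions: Pd2(dba)3 (2.5 mol %, zerovalent palladium), (R)-t-BuPHOX (6 mol %), toluene, 25 °C
Reagents that add atoms: none
Why: Ionisation of the allyl carbonate, loss of CO2 and C–C bond formation within the allyl palladium enolate (Tsuji-type decarboxylative asymmetric allylic alkylation of a vinylogous ester enol carbonate) create the quaternary centre, whose (R) configuration is set by the (R)-phosphinooxazoline ligand.

Step 5
Reactants: 6 (R)-6-allyl-3-isobutoxy-2,6-dimethylcyclohex-2-en-1-one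
Product: 8 (R)-4-allyl-2,4-dimethylcyclohex-2-en-1-one, via allylic alcohol 7 (not isolated)
Conditions: LiAlH4, Et2O, 0 °C; then 1 M aq. HCl, rt
Reagents that add atoms: none
Why: 1,2-Reduction of the vinylogous ester carbonyl followed by acid hydrolysis of the enol ether and loss of water transposes the carbonyl (Stork–Danheiser transposition) without touching the quaternary centre.

Step 6
Reactants: 8 (R)-4-allyl-2,4-dimethylcyclohex-2-en-1-one
Product: 9 2-[(1R)-1,3-dimethyl-4-oxocyclohex-2-en-1-yl]acetaldehyde
Conditions: OsO4 (2 mol %), NaIO4, 2,6-lutidine, dioxane/H2O (3:1), rt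
Reagents that add atoms: osmium tetroxide O=[Os](=O)(=O)=O; sodium periodate [Na+].[O-]I(=O)(=O)=O
Why: OsO4 dihydroxylates the electron-rich monosubstituted alkene much faster than the electron-poor trisubstituted enone and periodate cleaves the diol in situ (Lemieux–Johnson oxidation).

Step 7
Reactants: 10 3-methylbutan-2-one
Product: 11 3-methylbut-1-en-2-yl trifluoromethanesulfonate
Conditions: LDA, THF, −78 °C; PhNTf2, −78 → 0 °C
Reagents that add atoms: N-phenylbis(trifluoromethanesulfonimide) O=S(=O)(N(c1ccccc1)S(=O)(=O)C(F)(F)F)C(F)(F)F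
Why: LDA deprotonates the methyl group of the methyl ketone under kinetic control and the enolate is sulfonylated on oxygen (enol triflate formation).

Step 8
Reactants: 9 2-[(1R)-1,3-dimethyl-4-oxocyclohex-2-en-1-yl]acetaldehyde; 11 3-methylbut-1-en-2-yl trifluoromethanesulfonate
Product: 12 (4R)-4-(2-hydroxy-4-methyl-3-methylidenepentyl)-2,4-dimethylcyclohex-2-en-1-one (both carbinol epimers)
Conditions: CrCl2 (4 equiv), NiCl2 (1 mol %), DMF, rt
Reagents that add atoms: none
Why: The alkenylchromium reagent formed under nickel catalysis adds to aldehydes but not to ketones or enones (Nozaki–Hiyama–Kishi reaction), which places the methylidene group regiospecifically on C7; the carbinol centre forms unselectively and is removed in step 9.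

Step 9
Reactants: 12 (4R)-4-(2-hydroxy-4-methyl-3-methylidenepentyl)-2,4-dimethylcyclohex-2-en-1-one
Product: 13 (4R)-2,4-dimethyl-4-(4-methyl-3-methylidene-2-oxopentyl)cyclohex-2-en-1-one
Conditions: Dess–Martin periodinane, NaHCO3, CH2Cl2, 0 °C → rt; used at once
Reagents that add atoms: none
Why: Buffered Dess–Martin oxidation of the secondary allylic alcohol should give the sensitive α-methylene ketone without conjugate addition or epimerisation.

Step 10
Reactants: 13 (4R)-2,4-dimethyl-4-(4-methyl-3-methylidene-2-oxopentyl)cyclohex-2-en-1-one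
Product: 14 4β,10β-dimethyl-7β-isopropyl-5β-decalin-3,8-dione (cis-fused; formed together with its C4 and C7 epimers)
Conditions: mercury pool cathode, platinum anode, divided cell, Et4NOTs (0.2 M), MeCN/H2O (9:1), −2.0 V vs SCE, about 2.1 F/mol, 5 mM, rt
Reagents that add atoms: none
Why: At the cathode the exo-methylene ketone, the more easily reduced enone, takes up one electron, and the β-carbon C6 of its radical anion adds to the β-carbon C5 of the ring enone; a second electron and two protons from the aqueous medium then give the saturated 3,8-dione. The closest known reaction type is the Baizer-type electrohydrocyclisation (intramolecular electroreductive hydrocoupling) of bis-activated alkenes, bis-enones included. Ring B closes in a 6-exo-trig mode (C6 onto C5, with C4 exocyclic to the new ring). C5 is set by the tether: the C9–C8–C7 arm on the quaternary C10 reaches C5 only on the face anti to the C10 methyl group and the bond forms perpendicular to the enone plane, which by necessity gives the cis fusion. C4 and C7 arise by protonation of the two enolates, are not controlled here, and are converged in step 11. The step needs β,β-coupling in preference to two-electron saturation, β,α-coupling or intermolecular hydrodimerisation; this is secured by the six-membered ring that only the β,β-mode can form, by high dilution and by holding the potential at the first reduction wave.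

Step 11
Reactants: 14 4β,10β-dimethyl-7β-isopropyl-5β-decalin-3,8-dione (epimer mixture from step 10)
Product: 15 3,3-ethylenedioxy-4β,10β-dimethyl-7β-isopropyl-5β-decalin-8-one
Conditions: HO(CH2)2OH (1.3 equiv), TsOH·H2O (cat.), PhH, reflux, Dean–Stark, to constant epimer ratio
Reagents that add atoms: ethane-1,2-diol OCCO
Why: The unhindered C3 carbonyl is ketalised in preference to C8 (flanked by the isopropyl-bearing C7 and the neopentyl C9), and under these reversible acidic conditions C4 (through the enol ether) and C7 (through the C8 enol) equilibrate; because the axial dioxolane oxygen would be 1,3-diaxial to C6 in the non-steroid conformer, the steroid-like conformer with equatorial 4β-methyl and 7β-isopropyl groups should be the thermodynamic sink (selective ketalisation under thermodynamic control).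

Step 12
Reactants: 15 3,3-ethylenedioxy-4β,10β-dimethyl-7β-isopropyl-5β-decalin-8-one
Product: 16 3α-hydroxy-4β,10β-dimethyl-7β-isopropyl-5β-decalin-8-one, via dione 14 (not isolated)
Conditions: 1 M aq. HCl, THF, 0 °C → rt; NaHCO3 to pH 8; MeOH, −40 °C, NaBH4
Reagents that add atoms: water O
Why: Ketal hydrolysis releases 14 as the single 4β,7β epimer faster than it can enolise, and borohydride then attacks C3 axially from the open β face to give the equatorial 3α-alcohol, while C8 is shielded from axial attack by the syn-axial C10 methyl and from equatorial attack by the isopropyl group (chemo- and diastereoselective NaBH4 reduction).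

Step 13
Reactants: 16 3α-hydroxy-4β,10β-dimethyl-7β-isopropyl-5β-decalin-8-one
Product: 18 4,10β-dimethyl-7β-isopropyl-5β-decal-3-en-8-one, via sulfamate salt 17 (not isolated)
Conditions: Burgess reagent (MeO2CN(−)SO2N(+)Et3), toluene, rt → 70 °C; product kept away from base
Reagents that add atoms: none
Why: The sulfamate of the equatorial alcohol undergoes thermal syn-elimination (Burgess dehydration); the tertiary H4α is cis to the leaving group and cis-fused decalins favour the 3-ene, so the trisubstituted C3=C4 alkene should predominate over the 2-ene, with C7 untouched under the neutral conditions.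

Step 14
Reactants: 18 4,10β-dimethyl-7β-isopropyl-5β-decal-3-en-8-one
Product: 21 4α-acetoxy-3α-hydroxy-4β,10β-dimethyl-7β-isopropyl-5β-decalin-8-one, via iodo acetate 19 (not isolated), via acetoxonium acetate 20 (not isolated)
Conditions: I2, AgOAc, AcOH containing 1–2 equiv H2O, rt, dark; then 90 °C
Reagents that add atoms: silver acetate CC(=O)[O-].[Ag+]; water O
Why: In the Woodward cis-hydroxylation the iodonium ion forms on the open β face of the steroid-like conformer (the α face is screened by the axial C9 methylene), acetate opens it trans-diaxially at the tertiary C4 from the α face, the axial acetate displaces the axial 3β-iodide with inversion, and water hydrolyses the α-fused acetoxonium ion, so both oxygens end on the concave α face and the C4 methyl becomes β.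

Step 15
Reactants: 21 4α-acetoxy-3α-hydroxy-4β,10β-dimethyl-7β-isopropyl-5β-decalin-8-one
Product: 22 3α,4α-dihydroxy-4β,10β-dimethyl-7β-isopropyl-5β-decalin-8-one
Conditions: K2CO3 (cat.), MeOH, rt → 40 °C
Reagents that add atoms: none
Why: Methanolysis (transesterification) converges any 3-acetate formed by acyl migration to the diol and at the same time equilibrates C7, where the equatorial 7β-isopropyl epimer is strongly favoured because the equatorial 4β-methyl group now locks ring A in the steroid-like conformer.

Step 16
Reactants: 23 angelic acid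
Product: 24 (Z)-2-methylbut-2-en-1-ol
Conditions: LiAlH4, Et2O, 0 °C
Reagents that add atoms: none
Why: Hydride reduction of the carboxylic acid to the primary alcohol leaves the trisubstituted (Z)-alkene untouched and unisomerised.

Step 17
Reactants: 24 (Z)-2-methylbut-2-en-1-ol
Product: 25 [(2R,3S)-2,3-dimethyloxiran-2-yl]methanol
Conditions: Ti(OiPr)4 (cat.), D-(−)-diisopropyl tartrate (cat.), t-BuOOH, 4 Å molecular sieves, CH2Cl2, −20 °C
Reagents that add atoms: tert-butyl hydroperoxide CC(C)(C)OO
Why: Sharpless asymmetric epoxidation of the allylic alcohol is stereospecific (the two methyl groups stay trans), and the D-(−)-tartrate, opposite to the L-(+)-tartrate that converts geraniol into its (2S,3S)-epoxide, delivers oxygen to the face that gives the (2R,3S)-epoxy alcohol.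

Step 18
Reactants: 25 [(2R,3S)-2,3-dimethyloxiran-2-yl]methanol
Product: 26 (2S,3S)-2,3-dimethyloxirane-2-carboxylic acid
Conditions: RuCl3·xH2O (cat.), NaIO4, CCl4/MeCN/H2O, rt
Reagents that add atoms: sodium periodate [Na+].[O-]I(=O)(=O)=O; water O
Why: RuO4 generated catalytically oxidises the primary alcohol through the aldehyde hydrate to the acid without opening the epoxide (Sharpless ruthenium oxidation), the descriptor at C2 changing from R to S only through the change in CIP priorities.

Step 19
Reactants: 22 3α,4α-dihydroxy-4β,10β-dimethyl-7β-isopropyl-5β-decalin-8-one; 26 (2S,3S)-2,3-dimethyloxirane-2-carboxylic acid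
Product: 28 3α-[(2S,3S)-2,3-dimethyloxirane-2-carbonyloxy]-4α-hydroxy-4β,10β-dimethyl-7β-isopropyl-5β-decalin-8-one, via mixed anhydride 27 (not isolated)
Conditions: 26, 2,4,6-Cl3C6H2COCl, Et3N, THF, rt; then 22, DMAP, toluene, rt → 40 °C
Reagents that add atoms: none
Why: In the Yamaguchi esterification DMAP attacks the mixed anhydride at the less hindered epoxy-acyl carbonyl and the acylpyridinium ion acylates the equatorial secondary 3α-hydroxyl, the axial tertiary 4α-hydroxyl being inert, so no stereocentre is touched.

Step 20
Reactants: 28 3α-[(2S,3S)-2,3-dimethyloxirane-2-carbonyloxy]-4α-hydroxy-4β,10β-dimethyl-7β-isopropyl-5β-decalin-8-one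
Product: 29 CNP0221066.1 (4α-acetoxy-3α-[(2S,3S)-2,3-dimethyloxirane-2-carbonyloxy]-4β,10β-dimethyl-7β-isopropyl-5β-decalin-8-one)
Conditions: Ac2O (excess), DMAP, Et3N, CH2Cl2, 40 °C
Reagents that add atoms: acetic anhydride CC(=O)OC(C)=O
Why: DMAP-catalysed acetylation with excess anhydride esterifies the hindered tertiary alcohol, and the epoxy ester and the ketone (C7 already in its stable configuration) should tolerate the mildly basic conditions.

## Compound list

1 | 2-methylcyclohexane-1,3-dione | CC1C(=O)CCCC1=O | starting material
2 | 3-isobutoxy-2-methylcyclohex-2-en-1-one | CC1=C(OCC(C)C)CCCC1=O | intermediate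
3 | (±)-3-isobutoxy-2,6-dimethylcyclohex-2-en-1-one | CC1CCC(OCC(C)C)=C(C)C1=O | intermediate
4 | allyl chloroformate | C=CCOC(=O)Cl | starting material
5 | allyl (5-isobutoxy-2,6-dimethylcyclohexa-1,5-dien-1-yl) carbonate | C=CCOC(=O)OC1=C(C)CCC(OCC(C)C)=C1C | intermediate
6 | (R)-6-allyl-3-isobutoxy-2,6-dimethylcyclohex-2-en-1-one | C=CC[C@@]1(C)CCC(OCC(C)C)=C(C)C1=O | intermediate
7 | (6R)-6-allyl-3-isobutoxy-2,6-dimethylcyclohex-2-en-1-ol, both carbinol epimers, formed in situ | C=CC[C@@]1(C)CCC(OCC(C)C)=C(C)C1O | intermediate
8 | (R)-4-allyl-2,4-dimethylcyclohex-2-en-1-one | C=CC[C@@]1(C)CCC(=O)C(C)=C1 | intermediate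
9 | 2-[(1R)-1,3-dimethyl-4-oxocyclohex-2-en-1-yl]acetaldehyde | O=CC[C@@]1(C)CCC(=O)C(C)=C1 | intermediate
10 | 3-methylbutan-2-one | CC(=O)C(C)C | starting material
11 | 3-methylbut-1-en-2-yl trifluoromethanesulfonate | C=C(OS(=O)(=O)C(F)(F)F)C(C)C | intermediate
12 | (4R)-4-(2-hydroxy-4-methyl-3-methylidenepentyl)-2,4-dimethylcyclohex-2-en-1-one, both carbinol epimers | C=C(C(C)C)C(O)C[C@@]1(C)CCC(=O)C(C)=C1 | intermediate
13 | (4R)-2,4-dimethyl-4-(4-methyl-3-methylidene-2-oxopentyl)cyclohex-2-en-1-one (bis-enone) | C=C(C(C)C)C(=O)C[C@@]1(C)CCC(=O)C(C)=C1 | intermediate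
14 | 4β,10β-dimethyl-7β-isopropyl-5β-decalin-3,8-dione (cis-fused, eudesmane numbering) | C[C@H]1C(=O)CC[C@]2(C)CC(=O)[C@@H](C(C)C)C[C@@H]21 | intermediate
15 | 3,3-ethylenedioxy-4β,10β-dimethyl-7β-isopropyl-5β-decalin-8-one | C[C@H]1C2(OCCO2)CC[C@]3(C)CC(=O)[C@@H](C(C)C)C[C@@H]31 | intermediate
16 | 3α-hydroxy-4β,10β-dimethyl-7β-isopropyl-5β-decalin-8-one | C[C@H]1[C@H](O)CC[C@]2(C)CC(=O)[C@@H](C(C)C)C[C@@H]21 | intermediate
17 | triethylammonium salt of the 3α-O-(N-methoxycarbonylsulfamoyl) derivative of 16, formed in situ | C[C@H]1[C@H](OS(=O)(=O)[N-]C(=O)OC)CC[C@]2(C)CC(=O)[C@@H](C(C)C)C[C@@H]21.CC[NH+](CC)CC | intermediate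
18 | 4,10β-dimethyl-7β-isopropyl-5β-decal-3-en-8-one | CC1=CCC[C@]2(C)CC(=O)[C@@H](C(C)C)C[C@@H]21 | intermediate
19 | 4α-acetoxy-3β-iodo-4β,10β-dimethyl-7β-isopropyl-5β-decalin-8-one, formed in situ | CC(=O)O[C@]1(C)[C@@H](I)CC[C@]2(C)CC(=O)[C@@H](C(C)C)C[C@@H]21 | intermediate
20 | 2-methyl-1,3-dioxolan-2-ylium ion fused at C3–C4 on the α face, acetate salt, formed in situ | C[C+]1O[C@]2(C)[C@H](O1)CC[C@]3(C)CC(=O)[C@@H](C(C)C)C[C@@H]32.CC(=O)[O-] | intermediate
21 | 4α-acetoxy-3α-hydroxy-4β,10β-dimethyl-7β-isopropyl-5β-decalin-8-one | CC(=O)O[C@]1(C)[C@H](O)CC[C@]2(C)CC(=O)[C@@H](C(C)C)C[C@@H]21 | intermediate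
22 | 3α,4α-dihydroxy-4β,10β-dimethyl-7β-isopropyl-5β-decalin-8-one | O[C@]1(C)[C@H](O)CC[C@]2(C)CC(=O)[C@@H](C(C)C)C[C@@H]21 | intermediate
23 | angelic acid, (Z)-2-methylbut-2-enoic acid | C/C=C(/C)C(=O)O | starting material
24 | (Z)-2-methylbut-2-en-1-ol | C/C=C(/C)CO | intermediate
25 | [(2R,3S)-2,3-dimethyloxiran-2-yl]methanol | OC[C@@]1(C)O[C@H]1C | intermediate
26 | (2S,3S)-2,3-dimethyloxirane-2-carboxylic acid | OC(=O)[C@@]1(C)O[C@H]1C | intermediate
27 | (2S,3S)-2,3-dimethyloxirane-2-carboxylic 2,4,6-trichlorobenzoic anhydride, formed in situ | O=C(OC(=O)c1c(Cl)cc(Cl)cc1Cl)[C@@]1(C)O[C@H]1C | intermediate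
28 | 3α-[(2S,3S)-2,3-dimethyloxirane-2-carbonyloxy]-4α-hydroxy-4β,10β-dimethyl-7β-isopropyl-5β-decalin-8-one | O[C@]1(C)[C@H](OC(=O)[C@@]2(C)O[C@H]2C)CC[C@]2(C)CC(=O)[C@@H](C(C)C)C[C@@H]21 | intermediate
29 | CNP0221066.1, 4α-acetoxy-3α-[(2S,3S)-2,3-dimethyloxirane-2-carbonyloxy]-4β,10β-dimethyl-7β-isopropyl-5β-decalin-8-one | CC(=O)O[C@]1(C)[C@H](OC(=O)[C@@]2(C)O[C@H]2C)CC[C@]2(C)CC(=O)[C@@H](C(C)C)C[C@@H]21 | target

## Step count and risks

Total step count: 20. Longest linear sequence: 16 (steps 1–6, 8–15, 19, 20).

Steps most likely to fail: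

1. Step 10 (cathodic ring closure). The radical anion of the vinyl ketone may be protonated and reduced further before it cyclises (net saturation of the exo-methylene group), or may couple intermolecularly. Fallback, from 13: benzeneselenol with catalytic Et3N in CH2Cl2 at 0 °C adds only to the unhindered exo-methylene ketone and gives the β-(phenylselanyl) ketone F1. Bu3SnH and AIBN in refluxing benzene under slow addition then generate the primary C6 radical, which closes 6-exo onto C5 of the ring enone and is reduced at C4. The route is rejoined at 14 (same epimer mixture, which enters step 11).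

2. Step 13 (dehydration). The sulfamate may abstract the secondary cis hydrogen at C2 as well as the tertiary one at C4, eroding regioselectivity; any axial 3β-alcohol carried from step 12 can eliminate only toward C2. Fallback, from 15: hydrolysis as in step 12, but reduction of the released 14 with LiBH(s-Bu)3 in THF at −78 °C, which attacks C3 equatorially, gives the axial 3β-alcohol F2. POCl3 in pyridine (0 °C → rt) then effects anti-periplanar elimination of the axial dichlorophosphate with the trans-diaxial tertiary H4α. The route is rejoined at 18.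

3. Step 14 (Woodward cis-hydroxylation). Facial bias in iodonium formation may be insufficient, or the congested axial tertiary acetate may fail to displace iodide, so that the iodo acetate eliminates or is solvolysed without inversion. Fallback, from 18: mCPBA (NaHCO3, CH2Cl2, 0 °C) epoxidises the open β face to the 3β,4β-epoxide F3. Aqueous HClO4 in THF opens it trans-diaxially by attack of water on the tertiary C4 from the α face, giving the 3β,4α-diol F4. Dess–Martin oxidation of the secondary alcohol gives the 4α-hydroxy-3,8-dione F5, and NaBH4 in MeOH at −78 °C delivers hydride axially from the β face to the more electrophilic C3 carbonyl. The route is rejoined at 22.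

## Further compounds

F1 | step 10 | (4R)-2,4-dimethyl-4-[4-methyl-2-oxo-3-(phenylselanylmethyl)pentyl]cyclohex-2-en-1-one, both epimers at the chain carbon | CC(C)C(C[Se]c1ccccc1)C(=O)C[C@@]1(C)CCC(=O)C(C)=C1
F2 | step 13 | 3β-hydroxy-4β,10β-dimethyl-7β-isopropyl-5β-decalin-8-one | C[C@H]1[C@@H](O)CC[C@]2(C)CC(=O)[C@@H](C(C)C)C[C@@H]21
F3 | step 14 | 3β,4β-epoxy-4,10β-dimethyl-7β-isopropyl-5β-decalin-8-one | C[C@]12O[C@H]1CC[C@]3(C)CC(=O)[C@@H](C(C)C)C[C@@H]32
F4 | step 14 | 3β,4α-dihydroxy-4β,10β-dimethyl-7β-isopropyl-5β-decalin-8-one | O[C@]1(C)[C@@H](O)CC[C@]2(C)CC(=O)[C@@H](C(C)C)C[C@@H]21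
F5 | step 14 | 4α-hydroxy-4β,10β-dimethyl-7β-isopropyl-5β-decalin-3,8-dione | O[C@]1(C)C(=O)CC[C@]2(C)CC(=O)[C@@H](C(C)C)C[C@@H]21
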